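Each hydroxyquinone ring hides a 2-methyl-5-alkylresorcinol: the oxygens on C(OH) and on the carbonyl flanking the methyl-bearing carbon are meta. The route rests on a Danheiser benzannulation that builds this arene from an acyclic vinyl diazomethyl ketone (carrying the 2-methoxyphenethyl chain) and a siloxypropyne. In one operation a Wolff-derived vinylketene adds the alkyne; the [2+2] joins the future carbonyl carbon beside the phenethyl-bearing carbon to the hydroxyl-bearing carbon, and the 6π closure joins the other future carbonyl carbon to the carbon that later carries the ring-to-ring bond. Oxidative phenol coupling and Teuber oxidation of both rings then give the bis(hydroxyquinone).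

Key step: step 5

Remark: the target SMILES carries no stereodescriptor; there is no stereocenter, and the hindered ring-to-ring axis is formed as the racemate.

Step 1
Reactants: 1 pentane-2,4-dione; 2 1-(2-bromoethyl)-2-methoxybenzene
Product: 3 3-[2-(2-methoxyphenyl)ethyl]pentane-2,4-dione
Conditions: K2CO3, NaI (10 mol %), acetone, reflux
Reagents that add atoms: none
Why: C-alkylation of the acetylacetonate (SN2 on the primary halide with Finkelstein catalysis) should work because the soft, weakly basic enolate limits E2 to the styrene.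

Step 2
Reactants: 3 3-[2-(2-methoxyphenyl)ethyl]pentane-2,4-dione
Product: 5 5-(2-methoxyphenyl)-3-methylidenepentan-2-one, via hydroxymethyl diketone 4 (not isolated)
Conditions: 37% aq. CH2O, K2CO3, H2O/THF, 20 °C
Reagents that add atoms: formaldehyde, C=O
Why: Deacetylative methylenation: aldol addition of the diketone enolate to formaldehyde gives 4, and retro-Claisen loss of one acetyl group as acetate with β-elimination should leave the α-methylene ketone.

Step 3
Reactants: 5 5-(2-methoxyphenyl)-3-methylidenepentan-2-one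
Product: 7 1-diazo-5-(2-methoxyphenyl)-3-methylidenepentan-2-one, via trifluoroacetyl diketone 6 (not isolated)
Conditions: LiN(SiMe3)2, THF, −78 °C; CF3CO2CH2CF3; aq. HCl work-up; then 4-AcNHC6H4SO2N3, Et3N, H2O, MeCN, 20 °C
Reagents that add atoms: 4-acetamidobenzenesulfonyl azide, CC(=O)Nc1ccc(cc1)S(=O)(=O)N=[N+]=[N-]; 2,2,2-trifluoroethyl trifluoroacetate, O=C(OCC(F)(F)F)C(F)(F)F (its CF3CO group stays only in 6)
Why: Detrifluoroacetylative Regitz diazo transfer: kinetic deprotonation at the only enolizable α′ position (the methyl group) and Claisen trifluoroacetylation give 6, to which the sulfonyl azide transfers N2 with loss of the trifluoroacetyl group, so that diazomethane, which would add to the enone, is avoided.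

Step 4
Reactants: 8 prop-1-yn-1-yllithium
Product: 10 triisopropyl(prop-1-yn-1-yloxy)silane, via lithium ynolate 9 (not isolated)
Conditions: t-BuOOH, LiN(SiMe3)2, THF, −78 °C; then 8, −78 to 0 °C; then i-Pr3SiOTf, −78 to 20 °C
Reagents that add atoms: tert-butyl hydroperoxide, CC(C)(C)OO; triisopropylsilyl trifluoromethanesulfonate, CC(C)[Si](C(C)C)(C(C)C)OS(=O)(=O)C(F)(F)F
Why: Electrophilic oxygenation of the acetylide by lithium tert-butyl peroxide should give ynolate 9, which the bulky silyl triflate traps on oxygen to give the siloxyalkyne.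

Step 5
Reactants: 7 1-diazo-5-(2-methoxyphenyl)-3-methylidenepentan-2-one; 10 triisopropyl(prop-1-yn-1-yloxy)silane
Product: 15 5-[2-(2-methoxyphenyl)ethyl]-2-methyl-3-[(triisopropylsilyl)oxy]phenol, via vinylketene 11 (not isolated), via vinylcyclobutenone 12 (not isolated), via dienylketene 13 (not isolated), via cyclohexadienone 14 (not isolated)
Conditions: hν (254 nm), ClCH2CH2Cl, 20 °C; then 80 °C
Reagents that add atoms: none
Why: Danheiser benzannulation in its diazo ketone form: photochemical Wolff rearrangement of 7 (loss of N2, 1,2-shift of the alkenyl group) gives vinylketene 11, a polar [2+2] cycloaddition with 10 gives 12, 4π electrocyclic opening gives 13, 6π electrocyclization gives 14 and enolization gives 15. The closest known reaction type is the benzannulation of α,β-unsaturated α′-diazo ketones with 1-siloxyalkynes to resorcinol monosilyl ethers. The four-membered ring closes by [2+2] cycloaddition (ketene α-carbon to the oxygen-bearing alkyne carbon, ketene carbonyl carbon to the methyl-bearing alkyne carbon) and the six-membered ring by thermal 6π electrocyclic closure (ketene carbon to the terminal methylene carbon). The only stereocenter formed, C4 of 12, is lost on ring opening, so none needs control. The step needs regiocontrol in the [2+2], which the polarized siloxyalkyne secures because its nucleophilic methyl-bearing carbon attacks the ketene carbonyl carbon, placing the methyl group between the two oxygens; the constitution of 11 is fixed because only the alkenyl group can migrate. Heating after irradiation should convert remaining 12 and let the non-productive geometry of 13 return through 12.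

Step 6
Reactants: 15 5-[2-(2-methoxyphenyl)ethyl]-2-methyl-3-[(triisopropylsilyl)oxy]phenol; 15 5-[2-(2-methoxyphenyl)ethyl]-2-methyl-3-[(triisopropylsilyl)oxy]phenol
Product: 16 6,6'-bis[2-(2-methoxyphenyl)ethyl]-3,3'-dimethyl-4,4'-bis[(triisopropylsilyl)oxy]-[1,1'-biphenyl]-2,2'-diol (racemic axis)
Conditions: FeCl3 (10 mol %), t-BuOOt-Bu, (CF3)2CHOH, 20 °C
Reagents that add atoms: none
Why: Oxidative phenol homocoupling of two molecules of 15, catalysed by FeCl3 (trivalent iron) with the peroxide as terminal oxidant, should join two phenoxyl radicals at the free position ortho to OH and para to the siloxy group, the para position being shielded by the silyl ether; each molecule of 15 loses one ring hydrogen, the axis forms as the racemate, and an ortho–para or para–para isomer would give the same tetrol 17 in step 7.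

Step 7
Reactants: 16 6,6'-bis[2-(2-methoxyphenyl)ethyl]-3,3'-dimethyl-4,4'-bis[(triisopropylsilyl)oxy]-[1,1'-biphenyl]-2,2'-diol
Product: 18 4,4'-dihydroxy-2,2'-bis[2-(2-methoxyphenyl)ethyl]-5,5'-dimethyl-[1,1'-bi(cyclohexa-1,4-diene)]-3,3',6,6'-tetrone (the target), via biphenyltetrol 17 (not isolated)
Conditions: Bu4NF, AcOH, THF, 0 °C; then (KO3S)2NO, KH2PO4, H2O/acetone, 20 °C
Reagents that add atoms: potassium nitrosodisulfonate, [K+].[K+].[O]N(S(=O)(=O)[O-])S(=O)(=O)[O-]
Why: Buffered fluoride should cleave both aryl silyl ethers, and Teuber oxidation of each resorcinol ring of 17 at its only free CH, para to the 2-hydroxyl, should give the para-quinone while the 4-hydroxyl stays as the quinone OH.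

Compound list
1 | pentane-2,4-dione | CC(=O)CC(C)=O | starting material
2 | 1-(2-bromoethyl)-2-methoxybenzene | COc1ccccc1CCBr | starting material
3 | 3-[2-(2-methoxyphenyl)ethyl]pentane-2,4-dione | CC(=O)C(CCc1ccccc1OC)C(C)=O | intermediate
4 | 3-(hydroxymethyl)-3-[2-(2-methoxyphenyl)ethyl]pentane-2,4-dione | CC(=O)C(CO)(CCc1ccccc1OC)C(C)=O | intermediate
5 | 5-(2-methoxyphenyl)-3-methylidenepentan-2-one | CC(=O)C(=C)CCc1ccccc1OC | intermediate
6 | 1,1,1-trifluoro-7-(2-methoxyphenyl)-5-methylideneheptane-2,4-dione | O=C(CC(=O)C(=C)CCc1ccccc1OC)C(F)(F)F | intermediate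
7 | 1-diazo-5-(2-methoxyphenyl)-3-methylidenepentan-2-one | [N-]=[N+]=CC(=O)C(=C)CCc1ccccc1OC | intermediate
8 | prop-1-yn-1-yllithium | [Li]C#CC | starting material
9 | lithium prop-1-yn-1-olate | CC#C[O-].[Li+] | intermediate
10 | triisopropyl(prop-1-yn-1-yloxy)silane | CC#CO[Si](C(C)C)(C(C)C)C(C)C | intermediate
11 | 5-(2-methoxyphenyl)-3-methylidenepent-1-en-1-one (vinylketene) | O=C=CC(=C)CCc1ccccc1OC | intermediate
12 | 4-[4-(2-methoxyphenyl)but-1-en-2-yl]-2-methyl-3-[(triisopropylsilyl)oxy]cyclobut-2-en-1-one (racemic) | O=C1C(C)=C(O[Si](C(C)C)(C(C)C)C(C)C)C1C(=C)CCc1ccccc1OC | intermediate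
13 | (3E)-7-(2-methoxyphenyl)-2-methyl-5-methylidene-3-[(triisopropylsilyl)oxy]hepta-1,3-dien-1-one (C2 and C5 cis) | CC(=C=O)/C(O[Si](C(C)C)(C(C)C)C(C)C)=C\C(=C)CCc1ccccc1OC | intermediate
14 | 5-[2-(2-methoxyphenyl)ethyl]-2-methyl-3-[(triisopropylsilyl)oxy]cyclohexa-2,4-dien-1-one | O=C1CC(CCc2ccccc2OC)=CC(O[Si](C(C)C)(C(C)C)C(C)C)=C1C | intermediate
15 | 5-[2-(2-methoxyphenyl)ethyl]-2-methyl-3-[(triisopropylsilyl)oxy]phenol | Cc1c(O)cc(CCc2ccccc2OC)cc1O[Si](C(C)C)(C(C)C)C(C)C | intermediate
16 | 6,6'-bis[2-(2-methoxyphenyl)ethyl]-3,3'-dimethyl-4,4'-bis[(triisopropylsilyl)oxy]-[1,1'-biphenyl]-2,2'-diol (racemic axis) | Cc1c(O)c(-c2c(O)c(C)c(O[Si](C(C)C)(C(C)C)C(C)C)cc2CCc2ccccc2OC)c(CCc2ccccc2OC)cc1O[Si](C(C)C)(C(C)C)C(C)C | intermediate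
17 | 6,6'-bis[2-(2-methoxyphenyl)ethyl]-3,3'-dimethyl-[1,1'-biphenyl]-2,2',4,4'-tetrol | Cc1c(O)cc(CCc2ccccc2OC)c(-c2c(O)c(C)c(O)cc2CCc2ccccc2OC)c1O | intermediate
18 | 4,4'-dihydroxy-2,2'-bis[2-(2-methoxyphenyl)ethyl]-5,5'-dimethyl-[1,1'-bi(cyclohexa-1,4-diene)]-3,3',6,6'-tetrone | COc1ccccc1CCC1=C(C2=C(CCc3ccccc3OC)C(=O)C(O)=C(C)C2=O)C(=O)C(C)=C(O)C1=O | target

Total step count: 7. Longest linear sequence: 6 steps (1, 2, 3, 5, 6, 7); step 4 supplies the alkyne.

Steps most likely to fail

Step 5. The vinylketene may be lost to dimerization or to acylation of the phenol product before it meets the alkyne, and the anisole chromophore may slow the Wolff rearrangement by competing for light. The fallback reaches the same vinylketene thermally from a cyclobutenone. It sets out from 2: alkynylation with LiC≡CH·H2NCH2CH2NH2 in DMSO should give 1-(but-3-yn-1-yl)-2-methoxybenzene F1. A [2+2] cycloaddition with dichloroketene (Cl3CCOCl, Zn(Cu), Et2O) should give 4,4-dichloro-3-[2-(2-methoxyphenyl)ethyl]cyclobut-2-en-1-one F2. Reductive dechlorination (Zn, AcOH, TMEDA, EtOH) should give 3-[2-(2-methoxyphenyl)ethyl]cyclobut-2-en-1-one F3. Heating F3 with 10 in toluene at 80 °C opens the four-membered ring to vinylketene 11, which then follows the same cycloaddition and electrocyclization sequence. The fallback comes back to the route at 15.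

Step 6. The coupling may stall at the hindered tetra-ortho-substituted axis, or run on to C–O coupling, over-oxidation and oligomers. The fallback replaces the radical coupling by a halide homocoupling. It sets out from 15: desilylation (Bu4NF, AcOH, THF) should give 5-[2-(2-methoxyphenyl)ethyl]-2-methylbenzene-1,3-diol F4. Benzylation (BnBr, K2CO3, DMF) should give 1,3-bis(benzyloxy)-5-[2-(2-methoxyphenyl)ethyl]-2-methylbenzene F5. Iodination with N-iodosuccinimide in MeCN at the single type of free ring position should give 1,3-bis(benzyloxy)-4-iodo-5-[2-(2-methoxyphenyl)ethyl]-2-methylbenzene F6. Ullmann homocoupling of two molecules of F6 (Cu powder, DMF, 150 °C) should give 2,2',4,4'-tetrakis(benzyloxy)-6,6'-bis[2-(2-methoxyphenyl)ethyl]-3,3'-dimethyl-1,1'-biphenyl F7. Hydrogenolysis (H2, Pd/C, EtOAc/MeOH) leaves the anisole ethers untouched. The fallback comes back to the route at 17, which is oxidized as in the second stage of step 7.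

Step 3. The enolate of the α-methylene ketone may add to unreacted enone (Michael oligomerization) before it is trifluoroacetylated. The fallback masks the enone as a Mannich base during the diazo transfer. It sets out from 5: aza-Michael addition of Me2NH in THF should give 3-[(dimethylamino)methyl]-5-(2-methoxyphenyl)pentan-2-one F8. Kinetic enolization at the methyl group and trifluoroacetylation as in step 3 (NH4Cl work-up) should give 5-[(dimethylamino)methyl]-1,1,1-trifluoro-7-(2-methoxyphenyl)heptane-2,4-dione F9. Diazo transfer with the same sulfonyl azide should give 1-diazo-3-[(dimethylamino)methyl]-5-(2-methoxyphenyl)pentan-2-one F10. N-Methylation with MeI should give [2-(diazoacetyl)-4-(2-methoxyphenyl)butyl]trimethylammonium iodide F11, and β-elimination of trimethylamine with NaHCO3 brings the fallback back to the route at 7.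

Further compounds
F1 | step 5 | 1-(but-3-yn-1-yl)-2-methoxybenzene | C#CCCc1ccccc1OC
F2 | step 5 | 4,4-dichloro-3-[2-(2-methoxyphenyl)ethyl]cyclobut-2-en-1-one | O=C1C=C(CCc2ccccc2OC)C1(Cl)Cl
F3 | step 5 | 3-[2-(2-methoxyphenyl)ethyl]cyclobut-2-en-1-one | O=C1C=C(CCc2ccccc2OC)C1
F4 | step 6 | 5-[2-(2-methoxyphenyl)ethyl]-2-methylbenzene-1,3-diol | Cc1c(O)cc(CCc2ccccc2OC)cc1O
F5 | step 6 | 1,3-bis(benzyloxy)-5-[2-(2-methoxyphenyl)ethyl]-2-methylbenzene | Cc1c(OCc2ccccc2)cc(CCc2ccccc2OC)cc1OCc1ccccc1
F6 | step 6 | 1,3-bis(benzyloxy)-4-iodo-5-[2-(2-methoxyphenyl)ethyl]-2-methylbenzene | Cc1c(OCc2ccccc2)cc(CCc2ccccc2OC)c(I)c1OCc1ccccc1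
F7 | step 6 | 2,2',4,4'-tetrakis(benzyloxy)-6,6'-bis[2-(2-methoxyphenyl)ethyl]-3,3'-dimethyl-1,1'-biphenyl | Cc1c(OCc2ccccc2)cc(CCc2ccccc2OC)c(-c2c(OCc3ccccc3)c(C)c(OCc3ccccc3)cc2CCc2ccccc2OC)c1OCc1ccccc1
F8 | step 3 | 3-[(dimethylamino)methyl]-5-(2-methoxyphenyl)pentan-2-one | CC(=O)C(CN(C)C)CCc1ccccc1OC
F9 | step 3 | 5-[(dimethylamino)methyl]-1,1,1-trifluoro-7-(2-methoxyphenyl)heptane-2,4-dione | O=C(CC(=O)C(CN(C)C)CCc1ccccc1OC)C(F)(F)F
F10 | step 3 | 1-diazo-3-[(dimethylamino)methyl]-5-(2-methoxyphenyl)pentan-2-one | [N-]=[N+]=CC(=O)C(CN(C)C)CCc1ccccc1OC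
F11 | step 3 | [2-(diazoacetyl)-4-(2-methoxyphenyl)butyl]trimethylammonium iodide | [N-]=[N+]=CC(=O)C(C[N+](C)(C)C)CCc1ccccc1OC.[I-]
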